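- The constants of this system aren't given, so I read one from the last readings of the four runs. I call it the ring fraction f: X divided by all the Z that did not end in L, so f = X/(C − L), where C is the whole Z charged. It reads 0.255, 0.256, 0.251 and 0.252, with a mean of 0.254, about a quarter.

| flask | Z | E | temperature | remark | time |
|---|---|---|---|---|---|
| Thursday's | 20 mM | 1.5 equiv | 20 °C | run made earlier |  |
| Tuesday's | 20 mM | 2.1 equiv | 35 °C | run made earlier |  |
| Monday's | 20 mM | 3.3 equiv | 20 °C | run made earlier |  |
| Friday's | 10 mM | 1.5 equiv | 35 °C | run made earlier |  |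
| summer | 20 mM | 1.50 equiv | 35 °C | everything together at the start | 8.0 min |
| dusk | 20 mM (fed, over 3.0 min) | 1.50 equiv |  | the addition at −5 °C, then warmed to 35 °C; the feed brings no volume worth counting | 8.0 min |
| spring | 20 mM | 1.50 equiv |  | everything together at the start at −5 °C, warmed to 35 °C at 3.0 min | 8.0 min |
| dawn | 20 mM (fed, over 50 s) | 1.50 equiv | 35 °C | all else is in the flask from the start; the feed brings no volume worth counting | 8.0 min |
| noon | 20 mM (fed, over 3.0 min) | 1.50 equiv | 35 °C | all else is in the flask from the start; the feed brings no volume worth counting | 8.0 min |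
| winter | 20 mM | 1.50 equiv (fed, over 3.0 min) | 35 °C | all else is in the flask from the start; the feed brings no volume worth counting | 8.0 min |

| run | time / min | X / % | L / % |
|---|---|---|---|
| Thursday's | 0.833 | 4.8 | 8.9 |
| Thursday's | 3.00 | 13.6 | 22.3 |
| Thursday's | 4.00 | 14.5 | 24.8 |
| Thursday's | 6.00 | 18.4 | 26.4 |
| Thursday's | 10.0 | 18.9 | 25.8 |
| Tuesday's | 2.00 | 21.1 | 14.3 |
| Tuesday's | 4.00 | 21.3 | 15.5 |
| Tuesday's | 6.00 | 21.6 | 14.9 |
| Tuesday's | 8.00 | 21.6 | 14.8 |
| Tuesday's | 10.0 | 21.8 | 15.0 |
| Monday's | 4.00 | 20.2 | 12.4 |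
| Monday's | 8.00 | 21.0 | 11.6 |
| Monday's | 12.0 | 22.3 | 12.4 |
| Monday's | 15.0 | 21.5 | 12.1 |
| Monday's | 20.0 | 22.2 | 11.7 |
| Friday's | 0.833 | 12.9 | 9.9 |
| Friday's | 2.50 | 19.9 | 19.1 |
| Friday's | 4.00 | 19.3 | 19.5 |
| Friday's | 6.00 | 19.7 | 20.3 |
| Friday's | 10.0 | 20.1 | 20.3 |

(standard deviation of a reading: 0.5 percentage points)

* the best flask by share of X in X plus L; "all alike" if 1.5 percentage points covers them all (summer / dusk / spring / dawn / noon / winter / all alike)
* share of X in X plus L at the end, summer
* share of X in X plus L at the end, dusk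
* share of X in X plus L at the end, spring
* share of X in X plus L at the end, dawn
* share of X in X plus L at the end, noon
* share of X in X plus L at the end, winter

- a species is counted by the Z in it: one L counts as two

- With f in hand, the share of X in X plus L follows from L: share = f(C − L)/(f(C − L) + L).
- L is what varies: at 20 °C, Thursday's run ends with more L than Monday's, and Monday's has the richer E.
- I suppose that activated Z meets free Z to give L, while free Z meets E to become activated. Dividing one rate by the other, time and [Z] both drop out, which leaves a branch ratio (a selectivity factor) of activated Z to E.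
- [Z] does not stand in that ratio, so I expect a slow feed of Z to change it little. I therefore take Friday's L for summer, dawn and noon, and my estimate of the share is 49.9%.
- Winter's E is fed over 3.0 min onto the full charge of Z, so I expect its ratio to run high and its share to fall.
- The weak link is the fixed proportion between activated Z and X. In Friday's run the ring fraction reads 0.143 at 0.833 min, less than f, and reaches 0.246 by 2.50 min.
- Summer holds twice Friday's Z, so I expect it to react faster through that lag and to end a little below 49.9%. Noon's feed lasts 3.0 min, longer than the 2.50 min of that Friday reading, so I commit to about 49.9% for noon.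
- The forecast gives summer 50%, dusk 49.5%, spring 48.5%, dawn 53%, noon 63% and winter 27%, and names noon as best: “Noon keeps Z low while E is plentiful, which helps”. My estimate for noon stands lower than the forecast's.
- The simulated flasks give summer 47.8%, dusk 47.3%, spring 45.9%, dawn 49.0%, noon 50.9% and winter 30.7%, so noon is best.

    X ⇌ Q (K = 0.620, k = 0.0580 s⁻¹, Ea = 92.0 kJ mol⁻¹, ΔH = −12.0 kJ mol⁻¹)
    J ⇌ X (K = 0.420, k = 0.0310 s⁻¹, Ea = 92.0 kJ mol⁻¹, ΔH = −4.00 kJ mol⁻¹)
    Z + E → J (k = 2.00 L mol⁻¹ s⁻¹, Ea = 59.0 kJ mol⁻¹)
    Z + J → L (k = 0.680 L mol⁻¹ s⁻¹, Ea = 47.0 kJ mol⁻¹)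
    (constants at 35 °C)

- Noon ends 12 percentage points below the forecast, with L at 19.4% after 8.00 min; f on that L gives a share of 51.3%. The neighbouring flask is noon charged with 0.900 equiv of E. It ends with L at 39.6%, so f gives X as 15.3% and a share of 27.9%. That flask holds X at 14.8%, and its share is 27.2%.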